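**Plan**
1. Retrosynthesis: cut the O7–Si bond and the C8–prenyl bond (C8–I stands in for prenyl), then cut ring C at C2–C3 and C4–C4a. This removes C3–C4 as a two-carbon ketene equivalent (1-ethoxy-2-silylethyne) and leaves the O-aryl oxocarbenium ion ring A–O1(+)=C2H–ring B. The ion is traced to an α-acetoxy ether, then to the aryl ester C2(=O)–O1, then to 2-iodoresorcinol and 2,2-dimethylchromene-6-carboxylic acid.
2. Enabling feature: C2 lies between O1 and ring B, whose pyran oxygen is para to C2, so it ionizes easily. C4a of ring A is ortho to O1, para to O7 and the only free ortho carbon, so C4a=C8a–O1=C2(+) acts as a cationic 2-oxadiene.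
3. Forward order: the dimethylpyran ring on ring B is made first (propargyl ether Claisen), then the ester union with ring A, reductive acetylation, ring C by cationic [4+2] annulation, prenyl by Stille coupling, and desilylation.
4. Stereochemistry: C2 (S), the only stereocentre, is set in the annulation by a confined chiral counter-anion.
5. Iodine replaces prenyl until ring C exists, because a prenyl alkene ortho to O1 would trap the oxocarbenium ion by a six-ring Prins closure.

Key step: step 7

Remark: the facial sense that the chiral anion imposes on an acyclic O-aryl oxocarbenium ion cannot be assigned in advance; the acid enantiomer that delivers the (2S) product is to be chosen by a test reaction.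

**Step 1**
Reactants: 1 methyl 4-hydroxybenzoate; 2 3-chloro-3-methylbut-1-yne
Product: 3 methyl 4-[(2-methylbut-3-yn-2-yl)oxy]benzoate
Conditions: K2CO3, KI, CuI (cat.), acetone, reflux
Reagents that add atoms: none
Why: Copper-assisted O-alkylation of the phenoxide by the tertiary propargylic chloride (aryl propargyl ether synthesis) should proceed with the ester untouched.

**Step 2**
Reactants: 3 methyl 4-[(2-methylbut-3-yn-2-yl)oxy]benzoate
Product: 5 methyl 2,2-dimethyl-2H-chromene-6-carboxylate, via allenylphenol 4 (not isolated)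
Conditions: N,N-diethylaniline, 195 °C
Reagents that add atoms: none
Why: Aromatic propargyl Claisen rearrangement to the o-allenylphenol, followed by 1,5-hydrogen shift and oxa-6π electrocyclization, is the standard entry to 2,2-dimethyl-2H-chromenes; the two ortho positions are equivalent.

**Step 3**
Reactants: 5 methyl 2,2-dimethyl-2H-chromene-6-carboxylate
Product: 6 2,2-dimethyl-2H-chromene-6-carboxylic acid
Conditions: LiOH, THF/MeOH/H2O, 50 °C; then 1 M HCl
Reagents that add atoms: lithium hydroxide [Li+].[OH-]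
Why: Saponification of the methyl ester should be clean because the chromene is stable to aqueous base.

**Step 4**
Reactants: 7 2-iodobenzene-1,3-diol (2-iodoresorcinol)
Product: 8 3-[(tert-butyldimethylsilyl)oxy]-2-iodophenol
Conditions: TBSCl (1.0 equiv), imidazole, DMF, 0 °C
Reagents that add atoms: tert-butyldimethylsilyl chloride CC(C)(C)[Si](C)(C)Cl
Why: Silylation of one of the two equivalent hydroxyls of the symmetric diol gives the same product from either side; unreacted diol and bis-ether are to be separated and recycled.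

**Step 5**
Reactants: 6 2,2-dimethyl-2H-chromene-6-carboxylic acid; 8 3-[(tert-butyldimethylsilyl)oxy]-2-iodophenol
Product: 9 3-[(tert-butyldimethylsilyl)oxy]-2-iodophenyl 2,2-dimethyl-2H-chromene-6-carboxylate
Conditions: DCC, DMAP (cat.), CH2Cl2, 0 °C to rt
Reagents that add atoms: none
Why: Steglich esterification, in which acyl transfer through DMAP should overcome the hindrance of the ortho-iodo phenol; this step makes the future O1–C2 bond.

**Step 6**
Reactants: 9 3-[(tert-butyldimethylsilyl)oxy]-2-iodophenyl 2,2-dimethyl-2H-chromene-6-carboxylate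
Product: 11 (RS)-{3-[(tert-butyldimethylsilyl)oxy]-2-iodophenoxy}(2,2-dimethyl-2H-chromen-6-yl)methyl acetate, via aluminium hemiacetal 10 (not isolated)
Conditions: DIBAL-H, CH2Cl2, −78 °C; then pyridine, DMAP, Ac2O, −78 to −20 °C
Reagents that add atoms: acetic anhydride CC(=O)OC(C)=O
Why: Reductive acetylation of an ester: hydride addition at −78 °C should give a tetrahedral aluminium hemiacetal that is acetylated in place before it collapses; the new centre is racemic and is erased in step 7, and 11 is to be used without chromatography.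

**Step 7**
Reactants: 11 (RS)-{3-[(tert-butyldimethylsilyl)oxy]-2-iodophenoxy}(2,2-dimethyl-2H-chromen-6-yl)methyl acetate; 12 1-ethoxy-2-(trimethylsilyl)ethyne
Product: 17 (2S)-7-[(tert-butyldimethylsilyl)oxy]-2-(2,2-dimethyl-2H-chromen-6-yl)-8-iodo-2,3-dihydro-4H-chromen-4-one, via oxocarbenium ion 13 (not isolated), via ketenium ion 14 (not isolated), via 3-silyl enol ether 15 (not isolated), via ethyl enol ether 16 (not isolated)
Conditions: 12 (1.5 equiv), IDPi acid HN[P(=NSO2CF3)(O2C20H10Ar2)]2 (from 3,3'-Ar2-BINOL, Ar = 3,5-(CF3)2C6H3; 5 mol %) of the enantiomeric series that gives (2S)-17, toluene, −78 °C; then 1 M HCl, THF, 0 °C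
Reagents that add atoms: water O
Why: Proposed new method: the acid is silylated by 12 and the silylated catalyst removes the acetate of 11 to give the O-aryl oxocarbenium ion 13 paired with the chiral anion; the silicon-bearing carbon of 12 adds to C2 (bond C2–C3) to give ketenium ion 14, whose sp carbon C4 is attacked by C4a of ring A (bond C4–C4a), and the proton lost on rearomatization removes the C3 silyl group of 15, which returns the silyl cation to the catalyst and leaves enol ether 16 for hydrolysis to ketone 17. The closest known reaction types are the oxa-Povarov cationic [4+2] of O-aryl oxocarbenium ions with alkenes, chiral-anion-controlled additions of silyl nucleophiles to oxocarbenium ions made from acetoxy ethers, Lewis-acid additions of 1-alkoxy-2-silylalkynes to oxocarbenium ions, and Friedel–Crafts closure of ketenium ions onto arenes. Ring C closes by a stepwise formal [4+2]: intermolecular C2–C3 bond formation, then a 6-exo-dig Friedel–Crafts closure (with respect to the C4=O(+) bond) onto the ketenium carbon. C2 is set in the first C–C bond formation, where the confined anion should shield one face of the planar oxocarbenium ion. The step needs ionization on the acetate side (acetate is more Lewis basic and a better leaving group than the aryloxide), attack through the silylated alkyne carbon (oxygen and beta-silicon both stabilize 14), and closure at C4a only (C8 carries iodine, and the ortho carbons of ring B are meta to its oxygen). It also needs the absence of any pi-nucleophile near C2 (no prenyl group yet; the chromene alkene is not conjugated to C2).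

**Step 8**
Reactants: 17 (2S)-7-[(tert-butyldimethylsilyl)oxy]-2-(2,2-dimethyl-2H-chromen-6-yl)-8-iodo-2,3-dihydro-4H-chromen-4-one; 18 tributyl(3-methylbut-2-en-1-yl)stannane
Product: 19 (2S)-7-[(tert-butyldimethylsilyl)oxy]-2-(2,2-dimethyl-2H-chromen-6-yl)-8-(3-methylbut-2-en-1-yl)-2,3-dihydro-4H-chromen-4-one
Conditions: Pd2(dba)3 (2.5 mol %), AsPh3 (20 mol %), DMF, 70 °C
Reagents that add atoms: none
Why: Stille coupling: oxidative addition of zerovalent palladium to the aryl iodide, transmetalation of the prenyl group and reductive elimination at the less hindered allyl terminus should give the linear prenyl arene, and the neutral conditions should leave C2 untouched.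

**Step 9**
Reactants: 19 (2S)-7-[(tert-butyldimethylsilyl)oxy]-2-(2,2-dimethyl-2H-chromen-6-yl)-8-(3-methylbut-2-en-1-yl)-2,3-dihydro-4H-chromen-4-one
Product: 20 (2S)-2-(2,2-dimethyl-2H-chromen-6-yl)-7-hydroxy-8-(3-methylbut-2-en-1-yl)-2,3-dihydro-4H-chromen-4-one
Conditions: TBAF, AcOH, THF, 0 °C
Reagents that add atoms: none
Why: Fluoride cleavage of the aryl silyl ether, buffered by acetic acid so that no base is present that could open ring C by retro-oxa-Michael reaction and racemize C2.

**Compound list**
1 | methyl 4-hydroxybenzoate | COC(=O)c1ccc(O)cc1 | starting material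
2 | 3-chloro-3-methylbut-1-yne | CC(C)(Cl)C#C | starting material
3 | methyl 4-[(2-methylbut-3-yn-2-yl)oxy]benzoate | COC(=O)c1ccc(OC(C)(C)C#C)cc1 | intermediate
4 | methyl 4-hydroxy-3-(3-methylbuta-1,2-dien-1-yl)benzoate | COC(=O)c1ccc(O)c(C=C=C(C)C)c1 | intermediate (not isolated)
5 | methyl 2,2-dimethyl-2H-chromene-6-carboxylate | COC(=O)c1ccc2OC(C)(C)C=Cc2c1 | intermediate
6 | 2,2-dimethyl-2H-chromene-6-carboxylic acid | OC(=O)c1ccc2OC(C)(C)C=Cc2c1 | intermediate
7 | 2-iodobenzene-1,3-diol | Oc1cccc(O)c1I | starting material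
8 | 3-[(tert-butyldimethylsilyl)oxy]-2-iodophenol | CC(C)(C)[Si](C)(C)Oc1cccc(O)c1I | intermediate
9 | 3-[(tert-butyldimethylsilyl)oxy]-2-iodophenyl 2,2-dimethyl-2H-chromene-6-carboxylate | CC(C)(C)[Si](C)(C)Oc1cccc(OC(=O)c2ccc3OC(C)(C)C=Cc3c2)c1I | intermediate
10 | diisobutylaluminium alkoxide of the hemiacetal {3-[(tert-butyldimethylsilyl)oxy]-2-iodophenoxy}(2,2-dimethyl-2H-chromen-6-yl)methanol (racemic) | CC(C)C[Al](CC(C)C)OC(Oc1cccc(O[Si](C)(C)C(C)(C)C)c1I)c1ccc2OC(C)(C)C=Cc2c1 | intermediate (not isolated)
11 | (RS)-{3-[(tert-butyldimethylsilyl)oxy]-2-iodophenoxy}(2,2-dimethyl-2H-chromen-6-yl)methyl acetate | CC(=O)OC(Oc1cccc(O[Si](C)(C)C(C)(C)C)c1I)c1ccc2OC(C)(C)C=Cc2c1 | intermediate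
12 | 1-ethoxy-2-(trimethylsilyl)ethyne | CCOC#C[Si](C)(C)C | starting material
13 | {3-[(tert-butyldimethylsilyl)oxy]-2-iodophenyl}[(2,2-dimethyl-2H-chromen-6-yl)methylidene]oxonium, ion pair with the catalyst anion (cation shown) | CC1(C)C=Cc2cc(C=[O+]c3cccc(O[Si](C)(C)C(C)(C)C)c3I)ccc2O1 | intermediate (not isolated)
14 | (3R)-ketenium ion ethyl{3-{3-[(tert-butyldimethylsilyl)oxy]-2-iodophenoxy}-3-(2,2-dimethyl-2H-chromen-6-yl)-2-(trimethylsilyl)prop-1-en-1-ylidene}oxonium; same spatial arrangement at the stereocentre as C2 of 17, the descriptor is R because silicon raises the priority of the neighbouring carbon (cation shown) | CC[O+]=C=C([Si](C)(C)C)[C@H](Oc1cccc(O[Si](C)(C)C(C)(C)C)c1I)c1ccc2OC(C)(C)C=Cc2c1 | intermediate (not isolated)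
15 | tert-butyl{[(2R)-2-(2,2-dimethyl-2H-chromen-6-yl)-4-ethoxy-8-iodo-3-(trimethylsilyl)-2H-chromen-7-yl]oxy}dimethylsilane (same spatial arrangement as 17; descriptor R because of silicon on C3) | Ic1c(O[Si](C)(C)C(C)(C)C)ccc2c1O[C@H](c1ccc3c(c1)C=CC(C)(C)O3)C([Si](C)(C)C)=C2OCC | intermediate (not isolated)
16 | tert-butyl{[(2S)-2-(2,2-dimethyl-2H-chromen-6-yl)-4-ethoxy-8-iodo-2H-chromen-7-yl]oxy}dimethylsilane | Ic1c(O[Si](C)(C)C(C)(C)C)ccc2c1O[C@H](c1ccc3c(c1)C=CC(C)(C)O3)C=C2OCC | intermediate (not isolated)
17 | (2S)-7-[(tert-butyldimethylsilyl)oxy]-2-(2,2-dimethyl-2H-chromen-6-yl)-8-iodo-2,3-dihydro-4H-chromen-4-one | Ic1c(O[Si](C)(C)C(C)(C)C)ccc2c1O[C@H](c1ccc3c(c1)C=CC(C)(C)O3)CC2=O | intermediate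
18 | tributyl(3-methylbut-2-en-1-yl)stannane | CC(C)=CC[Sn](CCCC)(CCCC)CCCC | starting material
19 | (2S)-7-[(tert-butyldimethylsilyl)oxy]-2-(2,2-dimethyl-2H-chromen-6-yl)-8-(3-methylbut-2-en-1-yl)-2,3-dihydro-4H-chromen-4-one | CC(C)=CCc1c(O[Si](C)(C)C(C)(C)C)ccc2c1O[C@H](c1ccc3c(c1)C=CC(C)(C)O3)CC2=O | intermediate
20 | (2S)-2-(2,2-dimethyl-2H-chromen-6-yl)-7-hydroxy-8-(3-methylbut-2-en-1-yl)-2,3-dihydro-4H-chromen-4-one | CC(C)=CCc1c(O)ccc2c1O[C@H](c1ccc3c(c1)C=CC(C)(C)O3)CC2=O | target

**Totals**
Total step count: 9. Longest linear sequence: 8 steps (steps 1, 2, 3, 5, 6, 7, 8, 9).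

**Steps most likely to fail**

Step 7 (proposed new method). Possible failures are poor facial discrimination of the acyclic O-aryl oxocarbenium ion, loss of the silyl group from the ketenium ion before ring closure, and capture of the ketenium ion by acetate or adventitious water to give an open-chain ester. The fallback uses known reaction types only, sets out from ester 5 (with phenol 8) and returns at 17.
- Crossed Claisen condensation of 5 with the lithium enolate of ethyl acetate (LiHMDS, THF, −78 °C) would give ethyl 3-(2,2-dimethyl-2H-chromen-6-yl)-3-oxopropanoate F1.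
- Asymmetric transfer hydrogenation (RuCl(p-cymene)[(R,R)-TsDPEN], HCO2H/Et3N) would give ethyl (3R)-3-(2,2-dimethyl-2H-chromen-6-yl)-3-hydroxypropanoate F2; the (R,R)-catalyst is expected to give the (3R)-alcohol by analogy with simple aryl ketones.
- Mitsunobu etherification with phenol 8 (PPh3, DIAD, toluene, 0 °C, inversion) would give ethyl (3S)-3-{3-[(tert-butyldimethylsilyl)oxy]-2-iodophenoxy}-3-(2,2-dimethyl-2H-chromen-6-yl)propanoate F3.
- Neutral ester cleavage with Me3SnOH (1,2-dichloroethane, 70 °C) would give (3S)-3-{3-[(tert-butyldimethylsilyl)oxy]-2-iodophenoxy}-3-(2,2-dimethyl-2H-chromen-6-yl)propanoic acid F4.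
- Trifluoroacetic anhydride (CH2Cl2, 0 °C) would form the mixed anhydride (3S)-3-{3-[(tert-butyldimethylsilyl)oxy]-2-iodophenoxy}-3-(2,2-dimethyl-2H-chromen-6-yl)propanoic trifluoroacetic anhydride F5, which should close onto C4a by Friedel–Crafts acylation to give 17.

Step 6. The aluminium hemiacetal may collapse before acetylation because the aryloxide is a good leaving group, leading to over-reduction, and the labile acetoxy ether may ionize or hydrolyse on handling. The fallback sets out from ester 5 (with phenol 8) and returns at 11.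
- LiAlH4 (THF, 0 °C) would give (2,2-dimethyl-2H-chromen-6-yl)methanol F6.
- Mitsunobu etherification with phenol 8 (PPh3, DIAD, THF) would give tert-butyl{3-[(2,2-dimethyl-2H-chromen-6-yl)methoxy]-2-iodophenoxy}dimethylsilane F7.
- Oxidation with DDQ in the presence of acetic acid (CH2Cl2, 4 Å sieves, 0 °C) would give 11 by hydride abstraction from the p-alkoxybenzylic CH2 and capture of the oxocarbenium ion by acetate.

Step 8. Transmetalation may be slow at the aryl palladium flanked by two ortho oxygen substituents, and allyl transposition may give the 1,1-dimethylallyl isomer. The fallback sets out from 17 and returns at 19.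
- Stille coupling with allyltributylstannane (Pd2(dba)3, AsPh3, DMF, 70 °C), which has no regiochemical ambiguity, would give (2S)-8-allyl-7-[(tert-butyldimethylsilyl)oxy]-2-(2,2-dimethyl-2H-chromen-6-yl)-2,3-dihydro-4H-chromen-4-one F8.
- Cross-metathesis with 2-methylbut-2-ene (second-generation Grubbs catalyst RuCl2(=CHPh)(H2IMes)(PCy3), CH2Cl2, 40 °C) would give 19.

**Further compounds**
F1 | step 7 | ethyl 3-(2,2-dimethyl-2H-chromen-6-yl)-3-oxopropanoate | CCOC(=O)CC(=O)c1ccc2OC(C)(C)C=Cc2c1
F2 | step 7 | ethyl (3R)-3-(2,2-dimethyl-2H-chromen-6-yl)-3-hydroxypropanoate | CCOC(=O)C[C@@H](O)c1ccc2OC(C)(C)C=Cc2c1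
F3 | step 7 | ethyl (3S)-3-{3-[(tert-butyldimethylsilyl)oxy]-2-iodophenoxy}-3-(2,2-dimethyl-2H-chromen-6-yl)propanoate | CCOC(=O)C[C@H](Oc1cccc(O[Si](C)(C)C(C)(C)C)c1I)c1ccc2OC(C)(C)C=Cc2c1
F4 | step 7 | (3S)-3-{3-[(tert-butyldimethylsilyl)oxy]-2-iodophenoxy}-3-(2,2-dimethyl-2H-chromen-6-yl)propanoic acid | OC(=O)C[C@H](Oc1cccc(O[Si](C)(C)C(C)(C)C)c1I)c1ccc2OC(C)(C)C=Cc2c1
F5 | step 7 | (3S)-3-{3-[(tert-butyldimethylsilyl)oxy]-2-iodophenoxy}-3-(2,2-dimethyl-2H-chromen-6-yl)propanoic trifluoroacetic anhydride | FC(F)(F)C(=O)OC(=O)C[C@H](Oc1cccc(O[Si](C)(C)C(C)(C)C)c1I)c1ccc2OC(C)(C)C=Cc2c1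
F6 | step 6 | (2,2-dimethyl-2H-chromen-6-yl)methanol | OCc1ccc2OC(C)(C)C=Cc2c1
F7 | step 6 | tert-butyl{3-[(2,2-dimethyl-2H-chromen-6-yl)methoxy]-2-iodophenoxy}dimethylsilane | CC(C)(C)[Si](C)(C)Oc1cccc(OCc2ccc3OC(C)(C)C=Cc3c2)c1I
F8 | step 8 | (2S)-8-allyl-7-[(tert-butyldimethylsilyl)oxy]-2-(2,2-dimethyl-2H-chromen-6-yl)-2,3-dihydro-4H-chromen-4-one | C=CCc1c(O[Si](C)(C)C(C)(C)C)ccc2c1O[C@H](c1ccc3c(c1)C=CC(C)(C)O3)CC2=O
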